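The data were computed from invented constants; scatter was added.

Sunday's flask is followed here: solid substrate dissolves in a stirred liquid while partner is fed in, and the solid's reading is the one to watch.

| flask | solid substrate | partner | remark | time |
|---|---|---|---|---|
| Sunday's | 1.5 M | 1.95 M (fed, over 40 h) | the very flask that is asked about, followed so far; the fed solution adds 0.10 times the starting volume |  |
| Monday's | 1.5 M | 2.9 M (fed, over 40 h) | run made earlier; the fed solution adds 0.10 times the starting volume |  |
| flask | 1.5 M | 1.95 M (fed, over 40 h) | the fed solution adds 0.10 times the starting volume | 4.0 d |

| run | time / h | solid substrate / % | target / % |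
|---|---|---|---|
| Sunday's | 8.00 | 96.1 | 0.1 |
| Sunday's | 15.0 | 90.6 | 3.3 |
| Sunday's | 25.0 | 86.2 | 8.3 |
| Sunday's | 30.0 | 82.6 | 10.4 |
| Sunday's | 40.0 | 78.4 | 15.4 |
| Sunday's | 50.0 | 71.7 | 20.1 |
| Monday's | 2.50 | 100.7 | 0 |
| Monday's | 8.00 | 97.5 | 3.2 |
| Monday's | 15.0 | 92.6 | 6.1 |
| Monday's | 20.0 | 90.1 | 9.0 |
| Monday's | 30.0 | 82.4 | 13.1 |
| Monday's | 40.0 | 75.7 | 16.5 |

(scatter of a reading: 1 percentage point)

- a species is counted by the solid substrate in it: one side product counts as two
- charges are per starting volume, the dose included; the dosed solution carries all of it
- the analysis behind the earlier runs scatters by 1 percentage point, standard deviation
- at the start none of the solid substrate is in solution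
- what has only dissolved of solid substrate counts as not reacted
- a reading or a percentage of target counts all its forms, free or not
- the reaction counts as stopped when no species that holds the solid substrate changes by six tenths of a point or more over the second half of the time

- which holds at 4.0 d: what has brought the reaction to rest, or that it has not come to rest (for what has run out or reacted, a solid counts together with what of it has only dissolved) (the partner has run out first / all of the solid substrate has reacted / it is still moving)
- part of the solid substrate that has turned into other species by 4.0 d (what has only dissolved does not count)
- how much target there is at 4.0 d, in percent of the solid substrate charged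
- how much side product there is at 4.0 d, in percent of the solid substrate charged

The useful quantity is the emptying time of the solid, the time at which the charge would vanish at its average pace so far: the time of a reading divided by the fraction gone at that reading, 177 h from Sunday's last reading. On such a straight line the fraction left is one minus time over emptying time. Monday's flask, with 2.9 M of partner against 1.95 M, gives 165 h. Sunday's feed brings partner equal to the charged solid in 30.8 h, far less than the emptying time, so dissolving looks like the rate-limiting step.

From above, a pace slackening in proportion to what remains (first order through Sunday's last reading) leaves 52.8% of the solid at 4.0 d. From below, Monday's steeper line leaves 41.8%. The upper bound tightens by hand: Sunday's solid lost 14 percentage points by 25.0 h, then 15 points by 50.0 h, more in the second stretch than in the first, so within the scatter of 1 point no slackening shows, and Sunday's line leaves 45.8%. Dissolved substrate counts as unreacted; the balance gap at 8.00 h and 15.0 h in both runs averages 2.63%, which holds early side product as well and is taken as a rough allowance for dissolved substrate. This reckoning puts conversion between 51.7% and 58.3%.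

The forecast says it is still moving, with conversion 51%, target 34% and side product 17%, extrapolating “with slight slowing from shrinking solid area”. Its conversion lies just below the bracket.

At 4.0 d Sunday's flask gives this: it is still moving, with conversion 54.9%, target 29.0% and side product 26.0%. Its solid stands at 42.8%, between the two lines, and its conversion lies inside the bracket. The forecast parts from the flask on the split: the flask's side product lies 9 points above the forecast's.

    solid substrate ⇌ dissolved substrate, rate k1*(cs1 - [dissolved substrate]) while solid is left; crystals form when [dissolved substrate] > cs1 (solubility = 0.250 M, k = 1.05 × 10⁻⁵ /s)
    dissolved substrate + partner → target (k = 6.68 × 10⁻⁵ /M/s)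
    dissolved substrate + target → side product (k = 7.98 × 10⁻⁵ /M/s)
    solid product ⇌ target, rate k4*(cs4 - [target]) while solid is left; crystals form when [target] > cs4 (solubility = 0.610 M, k = 0.00104 /s)
    2 partner → self-condensation product (k = 1.05 × 10⁻⁶ /M/s)

Read at 6.0 d, the same flask takes the same reckoning: the emptying times of 165 h and 177 h leave 12.5% to 18.6% of the solid, and that flask holds 14.2%, with conversion 82.9%, target 28.6% and side product 54.3%.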